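**Plan**
- Retrosynthesis: (1) close the acid onto the neighbouring enol oxygen as an enol lactone; (2) cut the prenyl–C bond at the quaternary carbon (dearomative allylation of a benzene ring); (3) cut the ring–CH2 bond to the lavandulyl chain; (4) cut the benzylic C–phenyl bond; (5) cut the ether O–CH(Me) bond and the ketone C–ring bond of the dihydropyranone, back to 5,7-dihydroxycoumarin and tigloyl chloride.
- Forward: bought coumarin (benzene ring plus lactone ring) → dihydropyranone ring annulated first → phenyl added to the lactone ring → iodide → lavandulyl chain → prenyl group with dearomatisation → lactone opened.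
- Enabling feature: in the coumarin, C8–H lies between the lactone oxygen O1 and the free 7-OH, so C8/C7–OH is an enol-like C,O-dinucleophile matched to the 1,3-dielectrophile tigloyl chloride. The C3=C4 bond (used up in step 2) and the lactone ring (opened in step 8) are the helpers that send the acyl group to C8 and leave O7 as the only oxygen able to close the ring.
- Stereochemistry: cis-2,3-dimethyl pair from quinine-controlled oxa-Michael addition and kinetic protonation; benzylic centre from rhodium/(S)-SEGPHOS arylation; side-chain centre from (R)-lavandulol; quaternary carbon from palladium/chiral-ligand-controlled allylation.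

Key step: step 1

Remark: (R)-(−)-lavandulol is taken as a purchasable single enantiomer; its stereocentre is carried unchanged into the target (the descriptor changes from R to S only because CH2OH becomes the ring-bound CH2).
Remark: the target is drawn as one tautomer of an enolised cyclic β-triketone; the route delivers that compound whichever tautomer predominates.
Remark: tricyclic intermediates are numbered as pyrano[2,3-f]chromenes (O1, C2 lactone carbonyl, C4 benzylic carbon, C5 phenol carbon, C6, O7, C8 ether carbon, C9, C10 ketone); compounds 1 and 3 carry coumarin numbers.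

**Step 1**
Reactants: 1 5,7-dihydroxy-2H-chromen-2-one (5,7-dihydroxycoumarin); 2 (E)-2-methylbut-2-enoyl chloride (tigloyl chloride)
Product: 4 (8R,9S)-5-hydroxy-8,9-dimethyl-8,9-dihydro-2H,10H-pyrano[2,3-f]chromene-2,10-dione, via 8-tigloyl-5,7-dihydroxycoumarin 3 (not isolated)
Conditions: AlCl3 (4 equiv), PhNO2–CS2, 50 °C; cold aq. HCl quench, EtOAc extraction, crude 3 carried on; quinine (20 mol%), PhCl, 15 °C
Reagents that add atoms: none
Why: AlCl3-activated 2 acylates the coumarin at its C8, the carbon between the lactone oxygen O1 and the free 7-OH, to give the chelated 2-hydroxyaryl enone 3, and quinine then promotes the intramolecular oxa-Michael addition of the 7-OH to the β-carbon of the tiglyl group as a bifunctional Brønsted base (quinuclidine nitrogen to the phenol, its secondary hydroxyl to the ketone). The closest known reaction type is Friedel–Crafts C-acylation of a 7-hydroxycoumarin followed by cinchona-alkaloid-mediated enantioselective cyclisation of a 2-hydroxyaryl tiglyl ketone to a 2,3-dimethylchroman-4-one, here telescoped. The one new ring (O7–C8–C9–C10–C10a–C6a of 4) closes in the 6-endo-trig mode. The ether carbon C8 of 4 is set as R by the alkaloid-bound phenoxide attacking one enantioface of the s-cis enone, and C9 is set as S by kinetic protonation of the resulting enol on the face away from the new C8 methyl group, which gives the cis pair. The step needs C8 over C6 acylation, secured by the coumarin C3=C4 bond (the 7-hydroxycoumarin pattern reacts at C8); a single oxygen for ring closure, secured because O1 is locked in the lactone; and survival of the kinetic cis isomer, secured by the weak amine base at low temperature.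

**Step 2**
Reactants: 4 (8R,9S)-5-hydroxy-8,9-dimethyl-8,9-dihydro-2H,10H-pyrano[2,3-f]chromene-2,10-dione; 5 phenylboronic acid
Product: 6 (4S,8R,9S)-5-hydroxy-8,9-dimethyl-4-phenyl-3,4,8,9-tetrahydro-2H,10H-pyrano[2,3-f]chromene-2,10-dione
Conditions: Rh(acac)(C2H4)2 (3 mol%), (S)-SEGPHOS (3.3 mol%), 5 (5 equiv), 1,4-dioxane/H2O (10:1), 60 °C
Reagents that add atoms: none
Why: Rhodium-catalysed asymmetric 1,4-addition of an arylboronic acid to a coumarin (Hayashi–Miyaura reaction): the phenyl–rhodium species adds across C3=C4 with phenyl going to C4 on the enantioface selected by (S)-SEGPHOS, which should give 4S (the ligand antipode is taken if a test run shows the opposite sense), while the ketone, the phenol and the cis-dimethyl pair are untouched under these near-neutral conditions.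

**Step 3**
Reactants: 6 (4S,8R,9S)-5-hydroxy-8,9-dimethyl-4-phenyl-3,4,8,9-tetrahydro-2H,10H-pyrano[2,3-f]chromene-2,10-dione
Product: 7 (4S,8R,9S)-5-hydroxy-6-iodo-8,9-dimethyl-4-phenyl-3,4,8,9-tetrahydro-2H,10H-pyrano[2,3-f]chromene-2,10-dione
Conditions: NIS (1.05 equiv), TFA (10 mol%), MeCN, 0 °C to rt
Reagents that add atoms: N-iodosuccinimide, O=C1CCC(=O)N1I
Why: Electrophilic aromatic iodination: C6 is the only aromatic C–H left and is activated by the ortho 5-OH and the ortho ether oxygen O7, so iodine should enter there without touching a stereocentre.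

**Step 4**
Reactants: 8 (R)-lavandulol, (2R)-5-methyl-2-(prop-1-en-2-yl)hex-4-en-1-ol
Product: 9 (3R)-3-(iodomethyl)-2,6-dimethylhepta-1,5-diene (lavandulyl iodide)
Conditions: I2, PPh3, imidazole, CH2Cl2, 0 °C to rt
Reagents that add atoms: iodine, [I][I]
Why: Appel-type iodination of a primary alcohol (SN2 displacement of the alkoxyphosphonium group by iodide at CH2); the stereocentre is β to the reacting carbon and both alkenes are inert, so the configuration is carried over.

**Step 5**
Reactants: 7 (4S,8R,9S)-5-hydroxy-6-iodo-8,9-dimethyl-4-phenyl-3,4,8,9-tetrahydro-2H,10H-pyrano[2,3-f]chromene-2,10-dione; 9 (3R)-3-(iodomethyl)-2,6-dimethylhepta-1,5-diene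
Product: 11 (4S,8R,9S)-5-hydroxy-8,9-dimethyl-6-[(2S)-5-methyl-2-(prop-1-en-2-yl)hex-4-en-1-yl]-4-phenyl-3,4,8,9-tetrahydro-2H,10H-pyrano[2,3-f]chromene-2,10-dione, via lavandulylzinc iodide 10 (not isolated)
Conditions: 9, Zn dust (activated with 1,2-dibromoethane/TMSCl), LiCl, THF, 40 °C; then 7, Pd(OAc)2 (3 mol%), SPhos (6 mol%), THF, 25 to 50 °C, slow addition of 10 (1.5 equiv)
Reagents that add atoms: none
Why: Negishi sp3–sp2 coupling: zinc inserts into the primary C–I bond of 9, the alkylzinc iodide 10 transmetalates to the arylpalladium formed from 7, and the bulky biarylphosphine favours reductive elimination over β-hydride elimination; slow addition should let coupling outrun protonolysis by the free phenol, and the side-chain stereocentre, β to zinc, is not affected.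

**Step 6**
Reactants: 12 3-methylbut-2-en-1-ol (prenol)
Product: 13 tert-butyl 3-methylbut-2-en-1-yl carbonate
Conditions: Boc2O (1.2 equiv), DMAP (10 mol%), CH2Cl2, 0 °C to rt
Reagents that add atoms: di-tert-butyl dicarbonate, CC(C)(C)OC(=O)OC(=O)OC(C)(C)C
Why: DMAP-catalysed acylation of the primary allylic alcohol gives the mixed carbonate, the ionisable leaving group that allows base-free Tsuji–Trost chemistry in the next step.

**Step 7**
Reactants: 11 (4S,8R,9S)-5-hydroxy-8,9-dimethyl-6-[(2S)-5-methyl-2-(prop-1-en-2-yl)hex-4-en-1-yl]-4-phenyl-3,4,8,9-tetrahydro-2H,10H-pyrano[2,3-f]chromene-2,10-dione; 13 tert-butyl 3-methylbut-2-en-1-yl carbonate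
Product: 14 (4S,6S,8R,9S)-8,9-dimethyl-6-(3-methylbut-2-en-1-yl)-6-[(2S)-5-methyl-2-(prop-1-en-2-yl)hex-4-en-1-yl]-4-phenyl-3,4,8,9-tetrahydro-2H-pyrano[2,3-f]chromene-2,5,10(6H)-trione
Conditions: Pd2(dba)3 (2.5 mol%), DACH-phenyl Trost ligand (7.5 mol%, enantiomer giving 14), 13 (1.5 equiv), toluene, 0 °C to rt
Reagents that add atoms: none
Why: Tsuji–Trost allylic alkylation run as a catalytic asymmetric dearomatisation of a phenol: ionisation of 13 gives a π-prenyl palladium complex and tert-butoxide, which deprotonates the 5-OH; the phenoxide should attack the unsubstituted allyl terminus through C6 (the other ortho carbon C4a and the para carbon C10a are ring-fusion carbons, and O-allylation is reversible under palladium), and the chiral pocket of the ligand selects the face of the planar ring so that the new quaternary carbon is 6S (the enantiomer of the ligand is chosen by a test run, since the remote stereocentres give little bias).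

**Step 8**
Reactants: 14 (4S,6S,8R,9S)-8,9-dimethyl-6-(3-methylbut-2-en-1-yl)-6-[(2S)-5-methyl-2-(prop-1-en-2-yl)hex-4-en-1-yl]-4-phenyl-3,4,8,9-tetrahydro-2H-pyrano[2,3-f]chromene-2,5,10(6H)-trione
Product: 15 (3S)-3-[(2R,3S,8S)-5-hydroxy-2,3-dimethyl-8-(3-methylbut-2-en-1-yl)-8-[(2S)-5-methyl-2-(prop-1-en-2-yl)hex-4-en-1-yl]-4,7-dioxo-3,4,7,8-tetrahydro-2H-chromen-6-yl]-3-phenylpropanoic acid (CNP0150579.2)
Conditions: LiOH (3 equiv), THF/H2O (3:1), 0 °C; then 1 M HCl to pH 3–4, 0 °C
Reagents that add atoms: water, O (delivered as aqueous lithium hydroxide, [Li+].[OH-])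
Why: Saponification: the O1–C2 enol lactone is a vinylogous anhydride and the most electrophilic carbonyl, so hydroxide should open it at 0 °C to the carboxylate and the enolate of the cyclic triketone, a dianion in which C9–H is too weakly acidic for epimerisation or retro-oxa-Michael opening; mild acidification then gives 15 with all five stereocentres unchanged.

**Compound list**
1 | 5,7-dihydroxy-2H-chromen-2-one (5,7-dihydroxycoumarin) | O=C1C=Cc2c(O)cc(O)cc2O1 | starting material
2 | (E)-2-methylbut-2-enoyl chloride (tigloyl chloride) | C/C=C(\C)C(Cl)=O | starting material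
3 | 5,7-dihydroxy-8-[(E)-2-methylbut-2-enoyl]-2H-chromen-2-one | C/C=C(\C)C(=O)c1c(O)cc(O)c2C=CC(=O)Oc12 | intermediate
4 | (8R,9S)-5-hydroxy-8,9-dimethyl-8,9-dihydro-2H,10H-pyrano[2,3-f]chromene-2,10-dione | Oc1cc2O[C@H](C)[C@H](C)C(=O)c2c2OC(=O)C=Cc12 | intermediate
5 | phenylboronic acid | OB(O)c1ccccc1 | starting material
6 | (4S,8R,9S)-5-hydroxy-8,9-dimethyl-4-phenyl-3,4,8,9-tetrahydro-2H,10H-pyrano[2,3-f]chromene-2,10-dione | Oc1cc2O[C@H](C)[C@H](C)C(=O)c2c2OC(=O)C[C@@H](c3ccccc3)c12 | intermediate
7 | (4S,8R,9S)-5-hydroxy-6-iodo-8,9-dimethyl-4-phenyl-3,4,8,9-tetrahydro-2H,10H-pyrano[2,3-f]chromene-2,10-dione | Oc1c(I)c2O[C@H](C)[C@H](C)C(=O)c2c2OC(=O)C[C@@H](c3ccccc3)c12 | intermediate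
8 | (R)-lavandulol, (2R)-5-methyl-2-(prop-1-en-2-yl)hex-4-en-1-ol | C=C(C)[C@@H](CC=C(C)C)CO | starting material
9 | (3R)-3-(iodomethyl)-2,6-dimethylhepta-1,5-diene | C=C(C)[C@@H](CC=C(C)C)CI | intermediate
10 | [(2R)-5-methyl-2-(prop-1-en-2-yl)hex-4-en-1-yl]zinc iodide | C=C(C)[C@@H](CC=C(C)C)C[Zn]I | intermediate
11 | (4S,8R,9S)-5-hydroxy-8,9-dimethyl-6-[(2S)-5-methyl-2-(prop-1-en-2-yl)hex-4-en-1-yl]-4-phenyl-3,4,8,9-tetrahydro-2H,10H-pyrano[2,3-f]chromene-2,10-dione | Oc1c(C[C@H](CC=C(C)C)C(C)=C)c2O[C@H](C)[C@H](C)C(=O)c2c2OC(=O)C[C@@H](c3ccccc3)c12 | intermediate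
12 | 3-methylbut-2-en-1-ol (prenol) | CC(C)=CCO | starting material
13 | tert-butyl 3-methylbut-2-en-1-yl carbonate | CC(C)=CCOC(=O)OC(C)(C)C | intermediate
14 | (4S,6S,8R,9S)-8,9-dimethyl-6-(3-methylbut-2-en-1-yl)-6-[(2S)-5-methyl-2-(prop-1-en-2-yl)hex-4-en-1-yl]-4-phenyl-3,4,8,9-tetrahydro-2H-pyrano[2,3-f]chromene-2,5,10(6H)-trione | C=C(C)[C@@H](CC=C(C)C)C[C@]1(CC=C(C)C)C(=O)C3=C(OC(=O)C[C@H]3c4ccccc4)C2=C1O[C@H](C)[C@H](C)C2=O | intermediate
15 | (3S)-3-[(2R,3S,8S)-5-hydroxy-2,3-dimethyl-8-(3-methylbut-2-en-1-yl)-8-[(2S)-5-methyl-2-(prop-1-en-2-yl)hex-4-en-1-yl]-4,7-dioxo-3,4,7,8-tetrahydro-2H-chromen-6-yl]-3-phenylpropanoic acid | C=C(C)[C@@H](CC=C(C)C)C[C@]1(CC=C(C)C)C(=O)C([C@@H](CC(=O)O)c2ccccc2)=C(O)C2=C1O[C@H](C)[C@H](C)C2=O | target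

Total step count: 8. Longest linear sequence: 6 steps (steps 1, 2, 3, 5, 7, 8).

**Steps most likely to fail**

Step 7. The phenoxide may be allylated on oxygen faster than the ether re-ionises, the allyl fragment may be delivered to the wrong face of C6 because catalyst control over a planar ring with only remote stereocentres is weak, or the product enol lactone may be cleaved by the alkoxide that is released. The fallback sets out from 11 and comes back to the route at 15. Compound 11 would first be saponified (LiOH, THF/H2O, 0 °C, then mild acid) to the aromatic chromanone acid (3S)-3-[(2R,3S)-5,7-dihydroxy-2,3-dimethyl-8-[(2S)-5-methyl-2-(prop-1-en-2-yl)hex-4-en-1-yl]-4-oxo-3,4-dihydro-2H-chromen-6-yl]-3-phenylpropanoic acid F1. Its polyanion would then be C-prenylated with prenyl bromide in aqueous KOH at 0 °C, the classical dearomative C-alkylation of an acylphloroglucinol in which water suppresses O-alkylation and the bulky benzylic branch shields the other substituted ring carbon. This should give 15 directly together with its epimer at the quaternary carbon; stereocontrol is given up and the epimer would be removed by preparative HPLC.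

Step 5. The alkylzinc may be protonated by the phenol, transmetalation to the doubly ortho-substituted arylpalladium may be slow, and β-hydride elimination may return the reduced arene. The fallback sets out from 7 (with 9) and comes back at 11: a nickel-catalysed reductive cross-electrophile coupling of the aryl iodide with the alkyl iodide (NiI2, 4,4′-di-tert-butyl-2,2′-bipyridine, Zn dust, NaI, DMA, 40 °C), which needs no preformed organozinc and proceeds through an alkyl radical captured at nickel. This fallback makes no new compound (F0).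

Step 2. Addition of the phenyl–rhodium species to the electron-rich, peri-hindered coumarin may be so slow that protodeboronation of 5 uses up the reagent, or the 5-OH may erode facial selectivity. The fallback sets out from 4 and comes back at 6. An oxidative Heck arylation with 5 (Pd(OAc)2, 1,10-phenanthroline, O2, DMF, 80 °C) would put phenyl on C4 with the C3=C4 bond kept, giving (8R,9S)-5-hydroxy-8,9-dimethyl-4-phenyl-8,9-dihydro-2H,10H-pyrano[2,3-f]chromene-2,10-dione F2. A copper hydride-catalysed asymmetric conjugate reduction (Cu(OAc)2, (S)-DTBM-SEGPHOS or its antipode as a test run requires, diethoxymethylsilane, t-BuOH, toluene, 0 °C) would then set C4 by hydride delivery and give 6; the hindered, donor-substituted C10 ketone is expected to react more slowly than the enoate.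

**Further compounds**
F1 | step 7 | (3S)-3-[(2R,3S)-5,7-dihydroxy-2,3-dimethyl-8-[(2S)-5-methyl-2-(prop-1-en-2-yl)hex-4-en-1-yl]-4-oxo-3,4-dihydro-2H-chromen-6-yl]-3-phenylpropanoic acid | Oc1c(C[C@H](CC=C(C)C)C(C)=C)c2O[C@H](C)[C@H](C)C(=O)c2c(O)c1[C@@H](CC(=O)O)c1ccccc1
F0 | step 5 | none | none
F2 | step 2 | (8R,9S)-5-hydroxy-8,9-dimethyl-4-phenyl-8,9-dihydro-2H,10H-pyrano[2,3-f]chromene-2,10-dione | Oc1cc2O[C@H](C)[C@H](C)C(=O)c2c2OC(=O)C=C(c3ccccc3)c12
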